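**Plan**

Numbering used throughout: ring A (seven-membered) = C1(OTig)–C2H2–C3(Me)–C4H (C3–C4 epoxide)–C5(OTig)–C6(Me, ring fusion)–C7(H, ring fusion); ring B = C6–C7–C8(OH)(iPr)–C9H2–C10(OH); Tig = (E)-2-methylbut-2-enoyl.
Retrosynthesis: remove the two tiglates and the epoxide (back to a C5 enone with C3=C4 and a C1 ketone), cut C8–iPr, reconnect C1–C5 (retro glycol cleavage to a cyclobutane-1,2-diol), then cut C1–C7 and C5–C6 together by a retro-[2+2] into a ring B enone and a five-carbon enediol ether.
Enabling feature: in ring A the oxygenated carbons C1 and C5 flank the ring-fusion bond C6–C7 (O–C1–C7–C6–C5–O), which is the retron of a cleaved cyclobutane-1,2-diol C1–C5–C6–C7; the C8 oxygen next to C7 supplies the chromophore C8(=O)–C7=C6; C3 with its methyl lies midway between C1 and C5, so the five-carbon partner has a mirror plane and no regiochemistry arises.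
Forward: ring B is bought as an enantiopure cyclopentenone; the photocycloaddition gives a five-four-five tricycle with a temporary cyclobutane; isopropyl is added at C8; Pb(OAc)4 cuts the temporary C1–C5 bond and unveils ring A as a 1,5-dione; C1 reduction, C3=C4 enone formation, C5 reduction, epoxidation and two acylations finish.
Stereochemistry: C10 comes from the starting enone and directs the photocycloaddition (C6 and C7 cis, anti to the C10 oxygen); C8 by convex-face Grignard addition; C1 by hydride delivery from the C8 hydroxyl; C5 by convex-face Luche reduction; the epoxide by delivery from the C5 hydroxyl; both tiglates from the (E)-acid chloride.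

Key step: step 4

Notation and assumption: β is the face of the C6 methyl group and α the opposite face; 6–11 are drawn as the C3 epimer from attack on the face of 5 away from its methyl group, and the other C3 epimer or a cis-syn-cis cyclobutane isomer would be carried along, because C1 and C5 become trigonal in step 7 and C3 in step 10.

**Route**

Step 1
Reactants: 1 (S)-4-(tert-butyldimethylsilyloxy)cyclopent-2-en-1-one
Product: 2 (3S,4S)-4-(tert-butyldimethylsilyloxy)-3-methyl-1-(trimethylsilyloxy)cyclopent-1-ene (methyl trans to the silyloxy group)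
Conditions: Me2CuLi, TMSCl, THF, −78 °C; Et3N, then aqueous NaHCO3
Reagents that add atoms: lithium dimethylcuprate C[Cu-]C.[Li+]; chlorotrimethylsilane C[Si](C)(C)Cl
Why: Conjugate addition of a Gilman cuprate with in situ O-silylation should add methyl trans to the silyloxy group and trap the enolate before it can equilibrate and eliminate the β-silyloxy group; the new methyl-bearing stereocentre is erased in step 2.

Step 2
Reactants: 2 (3S,4S)-4-(tert-butyldimethylsilyloxy)-3-methyl-1-(trimethylsilyloxy)cyclopent-1-ene
Product: 3 (S)-4-(tert-butyldimethylsilyloxy)-3-methylcyclopent-2-en-1-one (ring B enone: C8=O, C7=C6(Me), C10–OTBS)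
Conditions: Pd(OAc)2 (1.05 equiv), MeCN, rt
Reagents that add atoms: none
Why: Saegusa–Ito oxidation, in which the palladium enolate can lose only the hydrogen on the methyl-bearing carbon by β-hydride elimination, should return the enone with the methyl on the β-carbon under neutral conditions that leave the C10 stereocentre untouched.

Step 3
Reactants: 4 dimethyl 3-methylpentanedioate (dimethyl 3-methylglutarate)
Product: 5 4-methyl-1,2-bis(trimethylsilyloxy)cyclopent-1-ene
Conditions: Na, TMSCl, toluene, reflux
Reagents that add atoms: chlorotrimethylsilane C[Si](C)(C)Cl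
Why: Rühlmann acyloin condensation should couple the two ester carbonyls reductively to the five-membered enediol and trap it as the bis-silyl ether; no stereocentre is set because the methyl carbon lies on the mirror plane.

Step 4
Reactants: 3 (S)-4-(tert-butyldimethylsilyloxy)-3-methylcyclopent-2-en-1-one; 5 4-methyl-1,2-bis(trimethylsilyloxy)cyclopent-1-ene
Product: 6 tricyclic photoadduct: ring B cyclopentanone (C8=O, 10β-OTBS, 6β-Me, 7β-H) fused across C6–C7 to the cyclobutane C1–C5–C6–C7, whose C1 and C5 each carry OSiMe3 and are bridged by C2H2–C3H(Me)–C4H2 (cis-anti-cis; 3-methyl on the face away from the cyclobutane)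
Conditions: hν (350 nm, Pyrex), 5 (4 equiv), degassed hexane, −20 °C
Reagents that add atoms: none
Why: Enone–alkene [2+2] photocycloaddition: n→π* excitation and intersystem crossing give triplet 3, which is trapped by the electron-rich enediol ether 5 to a triplet 1,4-biradical that closes after spin inversion; the closest known reaction type is the photocycloaddition of cyclopentenones to 1,2-bis(trimethylsilyloxy)cycloalkenes followed by glycol cleavage as a two-carbon ring expansion. The only ring closed is the cyclobutane C1–C5–C6–C7, formed by intermolecular [2+2] union of the two alkenes (bonds C5–C6 and C1–C7), and the C1–C5 bond of the donor becomes a temporary ring bond. C6 and C7 are set cis because a trans-fused bicyclo[3.2.0]heptanone is too strained, and on the α face because the silyloxy group on the adjacent C10 shields the β face of the carbon where bonding starts. C1 and C5 are cis because they come from a ring alkene; their orientation and that of the C3 methyl are erased in steps 7 and 10. The step needs facial selectivity at 3, which the C10 substituent should secure, and no regioselectivity, because the mirror plane of 5 through C3 makes C1 and C5 equivalent; excess 5 and the β-methyl group should suppress enone dimerization.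

Step 5
Reactants: 6 tricyclic photoadduct (C8 ketone)
Product: 7 8α-hydroxy-8β-isopropyl analogue of 6 (tertiary carbinol at C8; 10β-OTBS, 6β-Me, 7β-H, 1,5-bis(trimethylsilyloxy), 3-Me)
Conditions: iPrMgCl, LaCl3·2LiCl, THF, 0 °C; aqueous NH4Cl
Reagents that add atoms: isopropylmagnesium chloride CC(C)[Mg]Cl
Why: Lanthanide-promoted Grignard 1,2-addition, which suppresses enolization and β-hydride reduction, should occur from the convex β face of the bicyclo[3.2.0]heptanone unit, opposite the cyclobutane and its inward-pointing C1 silyloxy group, setting C8 with isopropyl β and hydroxyl α.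

Step 6
Reactants: 7 8α-hydroxy-8β-isopropyl tricycle with two OSiMe3 groups
Product: 8 cis-cyclobutane-1,5-diol: 1,5,8α-trihydroxy-8β-isopropyl-3,6β-dimethyl-10β-(tert-butyldimethylsilyloxy) tricycle (7β-H)
Conditions: K2CO3 (cat.), MeOH, 0 °C to rt
Reagents that add atoms: none
Why: Base-catalysed methanolysis of silyl ethers should remove the two labile trimethylsilyl groups and leave the hindered secondary tert-butyldimethylsilyl ether in place.

Step 7
Reactants: 8 cis-cyclobutane-1,5-diol
Product: 9 8α-hydroxy-8β-isopropyl-3,6β-dimethyl-10β-(tert-butyldimethylsilyloxy)-7βH-cis-bicyclo[5.3.0]decane-1,5-dione (ring A = C1–C7, ketones at C1 and C5)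
Conditions: Pb(OAc)4, CH2Cl2, 0 °C
Reagents that add atoms: none
Why: Criegee glycol cleavage through the cyclic lead diolate, helped by release of four-ring strain, should break the temporary C1–C5 bond and expand to ring A, while the mildly acidic medium avoids retro-aldol opening at C7–C8 and epimerization at C7.

Step 8
Reactants: 9 hydroxy 1,5-dione
Product: 10 1β,8α-dihydroxy-8β-isopropyl-3,6β-dimethyl-10β-(tert-butyldimethylsilyloxy)-7βH-cis-bicyclo[5.3.0]decan-5-one
Conditions: Me4NBH(OAc)3, MeCN/AcOH (1:1), −30 °C
Reagents that add atoms: none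
Why: Saksena–Evans hydroxyl-directed reduction should exchange the C8 hydroxyl onto boron and deliver hydride internally to the α face of the C1 ketone, giving the 1β-alcohol, while the C5 ketone, which has no free β-hydroxyl because C10 is silylated, is left alone.

Step 9
Reactants: 10 1β,8α-diol 5-ketone
Product: 11 1β-tigloyloxy-8α-hydroxy-8β-isopropyl-3,6β-dimethyl-10β-(tert-butyldimethylsilyloxy)-7βH-cis-bicyclo[5.3.0]decan-5-one
Conditions: tigloyl chloride, pyridine, DMAP (cat.), CH2Cl2, 0 °C to rt
Reagents that add atoms: tigloyl chloride C/C=C(\C)C(=O)Cl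
Why: DMAP-catalysed acylation should esterify the secondary C1 hydroxyl only, since the C8 hydroxyl is tertiary and any transannular hemiketal with the C5 ketone is in equilibrium with the open hydroxy ketone; pyridine as base avoids deconjugation of the (E)-enoyl unit.

Step 10
Reactants: 11 1β-tiglate 5-ketone
Product: 12 1β-tigloyloxy-8α-hydroxy-8β-isopropyl-3,6β-dimethyl-10β-(tert-butyldimethylsilyloxy)-7βH-cis-bicyclo[5.3.0]dec-3-en-5-one (enone C5=O, C4=C3(Me))
Conditions: IBX, DMSO/fluorobenzene, 70 °C
Reagents that add atoms: none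
Why: IBX dehydrogenation of a ketone to an enone should place the double bond at C3=C4 only, because C5 can enolize solely toward C4 (C6 is quaternary), and both C3 epimers converge here.

Step 11
Reactants: 12 C3-ene-5-one
Product: 13 1β-tigloyloxy-5α,8α-dihydroxy-8β-isopropyl-3,6β-dimethyl-10β-(tert-butyldimethylsilyloxy)-7βH-cis-bicyclo[5.3.0]dec-3-ene
Conditions: NaBH4, CeCl3·7H2O, MeOH, −78 to −40 °C
Reagents that add atoms: none
Why: Luche reduction should give clean 1,2-reduction, with hydride expected from the convex β face because, with the fully substituted C8 pseudo-equatorial on ring A, the ring B carbon C10 sits pseudo-axial on the α face next to C5, so the 5α-alcohol should form while the tiglate survives.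

Step 12
Reactants: 13 5α-allylic alcohol
Product: 14 3α,4α-epoxy-1β-tigloyloxy-5α,8α-dihydroxy-8β-isopropyl-3β,6β-dimethyl-10β-(tert-butyldimethylsilyloxy)-7βH-cis-bicyclo[5.3.0]decane
Conditions: VO(acac)2 (cat.), t-BuOOH, CH2Cl2, 0 °C to rt
Reagents that add atoms: tert-butyl hydroperoxide CC(C)(C)OO
Why: Vanadium-catalysed hydroxyl-directed (Sharpless–Michaelson) epoxidation should deliver oxygen to the C3=C4 alkene on the face of the allylic C5 hydroxyl, giving the α-epoxide, while the electron-poor tiglate alkene is inert.

Step 13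
Reactants: 14 epoxy 5α-alcohol
Product: 15 3α,4α-epoxy-1β,5α-bis(tigloyloxy)-8α-hydroxy-8β-isopropyl-3β,6β-dimethyl-10β-(tert-butyldimethylsilyloxy)-7βH-cis-bicyclo[5.3.0]decane
Conditions: tigloyl chloride, pyridine, DMAP, CH2Cl2, rt
Reagents that add atoms: tigloyl chloride C/C=C(\C)C(=O)Cl
Why: DMAP-catalysed acylation should esterify the only free secondary hydroxyl (C5), the tertiary C8 hydroxyl being unreactive, under non-alkoxide conditions that avoid Payne rearrangement of the epoxy alcohol.

Step 14
Reactants: 15 bis-tiglate silyl ether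
Product: 16 CNP0265715.1: 3α,4α-epoxy-1β,5α-bis(tigloyloxy)-8α,10β-dihydroxy-8β-isopropyl-3β,6β-dimethyl-7βH-cis-bicyclo[5.3.0]decane
Conditions: HF·pyridine, pyridine, THF, 0 °C to rt
Reagents that add atoms: none
Why: Fluoride-mediated desilylation under pyridine-buffered, non-basic conditions should free the C10 hydroxyl without opening the trisubstituted epoxide or causing 1,3-acyl migration from C5.

**Compound list**

1 | (S)-4-(tert-butyldimethylsilyloxy)cyclopent-2-en-1-one | O=C1C=C[C@@H](O[Si](C)(C)C(C)(C)C)C1 | starting material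
2 | (3S,4S)-4-(tert-butyldimethylsilyloxy)-3-methyl-1-(trimethylsilyloxy)cyclopent-1-ene | C[Si](C)(C)OC1=C[C@H](C)[C@@H](O[Si](C)(C)C(C)(C)C)C1 | intermediate
3 | (S)-4-(tert-butyldimethylsilyloxy)-3-methylcyclopent-2-en-1-one | O=C1C=C(C)[C@@H](O[Si](C)(C)C(C)(C)C)C1 | intermediate
4 | dimethyl 3-methylpentanedioate | COC(=O)CC(C)CC(=O)OC | starting material
5 | 4-methyl-1,2-bis(trimethylsilyloxy)cyclopent-1-ene | CC1CC(O[Si](C)(C)C)=C(O[Si](C)(C)C)C1 | intermediate
6 | tricyclic photoadduct (C8 ketone, cyclobutane C1–C5–C6–C7, 1,5-bis(trimethylsilyloxy), 10β-OTBS) | O=C1C[C@H](O[Si](C)(C)C(C)(C)C)[C@]2(C)[C@H]1[C@@]3(O[Si](C)(C)C)C[C@H](C)C[C@@]23O[Si](C)(C)C | intermediate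
7 | 8α-hydroxy-8β-isopropyl tricycle (1,5-bis(trimethylsilyloxy), 10β-OTBS) | CC(C)[C@]1(O)C[C@H](O[Si](C)(C)C(C)(C)C)[C@]2(C)[C@H]1[C@@]3(O[Si](C)(C)C)C[C@H](C)C[C@@]23O[Si](C)(C)C | intermediate
8 | cis-cyclobutane-1,5-diol (1,5,8α-triol, 10β-OTBS) | CC(C)[C@]1(O)C[C@H](O[Si](C)(C)C(C)(C)C)[C@]2(C)[C@H]1[C@@]3(O)C[C@H](C)C[C@@]23O | intermediate
9 | 8α-hydroxy-8β-isopropyl-3,6β-dimethyl-10β-(tert-butyldimethylsilyloxy)-7βH-cis-bicyclo[5.3.0]decane-1,5-dione | CC(C)[C@]1(O)C[C@H](O[Si](C)(C)C(C)(C)C)[C@]2(C)[C@H]1C(=O)C[C@H](C)CC2=O | intermediate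
10 | 1β,8α-dihydroxy 5-ketone | CC(C)[C@]1(O)C[C@H](O[Si](C)(C)C(C)(C)C)[C@]2(C)[C@H]1[C@@H](O)C[C@H](C)CC2=O | intermediate
11 | 1β-tigloyloxy 5-ketone | CC(C)[C@]1(O)C[C@H](O[Si](C)(C)C(C)(C)C)[C@]2(C)[C@H]1[C@@H](OC(=O)/C(C)=C/C)C[C@H](C)CC2=O | intermediate
12 | 1β-tigloyloxy C3-en-5-one | CC(C)[C@]1(O)C[C@H](O[Si](C)(C)C(C)(C)C)[C@]2(C)[C@H]1[C@@H](OC(=O)/C(C)=C/C)CC(C)=CC2=O | intermediate
13 | 1β-tigloyloxy 5α-allylic alcohol | CC(C)[C@]1(O)C[C@H](O[Si](C)(C)C(C)(C)C)[C@]2(C)[C@H]1[C@@H](OC(=O)/C(C)=C/C)CC(C)=C[C@@H]2O | intermediate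
14 | 3α,4α-epoxy 5α-alcohol, 1β-tiglate | CC(C)[C@]1(O)C[C@H](O[Si](C)(C)C(C)(C)C)[C@]2(C)[C@H]1[C@@H](OC(=O)/C(C)=C/C)C[C@]3(C)O[C@@H]3[C@@H]2O | intermediate
15 | 3α,4α-epoxy 1β,5α-bis-tiglate, 10β-OTBS | CC(C)[C@]1(O)C[C@H](O[Si](C)(C)C(C)(C)C)[C@]2(C)[C@H]1[C@@H](OC(=O)/C(C)=C/C)C[C@]3(C)O[C@@H]3[C@@H]2OC(=O)/C(C)=C/C | intermediate
16 | CNP0265715.1 | CC(C)[C@]1(O)C[C@H](O)[C@]2(C)[C@H]1[C@@H](OC(=O)/C(C)=C/C)C[C@]3(C)O[C@@H]3[C@@H]2OC(=O)/C(C)=C/C | target

**Summary**

Total step count: 14. Longest linear sequence: 13 steps (from 1 through steps 1, 2 and 4–14).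

Steps most likely to fail:

Step 4. The risk is slow bond formation between two fully substituted carbons, which lets enone photoreduction or dimerization compete, and incomplete facial discrimination at 3. The fallback leaves photochemistry for a ground-state polar formal [2+2] that sets out again from 3 and 5. With catalytic Tf2NH in CH2Cl2 at −78 °C the silylium-activated enone should accept a Mukaiyama–Michael addition of 5 at C6, anti to the silyloxy group. The ring B silyl enol ether formed should then close onto the C1 silyloxycarbenium ion in an aldol-type four-ring closure. This would give 6 directly, where the route is rejoined; the fallback makes no new compound (F0).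

Step 11. The risk is hydride entering the α face if ring A prefers the conformer with the C6 methyl pseudo-axial, which would give the 5β-alcohol and then the β-epoxide in step 12. The fallback changes from external to internal hydride delivery, which operates through that same conformer. From 12, HF·pyridine would free the C10 hydroxyl to give the hydroxy enone F1. Me4NBH(OAc)3 in MeCN/AcOH should then deliver hydride from the C10 oxygen and give the 1,3-anti diol F2, which has the 5α-hydroxyl and the C5/C10 relationship of the target. Selective silylation of the more exposed, convex-face C10 hydroxyl (TBSCl, imidazole, DMF, 0 °C) would come back to 13.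

Step 5. The risk is β-hydride transfer from the isopropyl reagent, or enolization with loss of the β-silyloxy group, in place of addition to the hindered C8 ketone. The fallback sets out from 6 and uses the smaller sp2 nucleophile 2-propenylmagnesium bromide with CeCl3 in THF at −78 °C, which cannot reduce by β-hydride transfer. This would give the isopropenyl carbinol F3. Hydrogenation of its 1,1-disubstituted alkene (H2, PtO2, EtOAc) would come back to 7.

**Further compounds**

F0 | step 4 | none | none
F1 | step 11 | 1β-tigloyloxy-8α,10β-dihydroxy-8β-isopropyl-3,6β-dimethyl-7βH-cis-bicyclo[5.3.0]dec-3-en-5-one | CC(C)[C@]1(O)C[C@H](O)[C@]2(C)[C@H]1[C@@H](OC(=O)/C(C)=C/C)CC(C)=CC2=O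
F2 | step 11 | 1β-tigloyloxy-5α,8α,10β-trihydroxy-8β-isopropyl-3,6β-dimethyl-7βH-cis-bicyclo[5.3.0]dec-3-ene | CC(C)[C@]1(O)C[C@H](O)[C@]2(C)[C@H]1[C@@H](OC(=O)/C(C)=C/C)CC(C)=C[C@@H]2O
F3 | step 5 | 8α-hydroxy-8β-(prop-1-en-2-yl) analogue of 7 | C=C(C)[C@]1(O)C[C@H](O[Si](C)(C)C(C)(C)C)[C@]2(C)[C@H]1[C@@]3(O[Si](C)(C)C)C[C@H](C)C[C@@]23O[Si](C)(C)C
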